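## Retrosynthetic overview
1. Target ⇒ one O‑methylation and one hydroquinone→quinone oxidation of a triaryl bis‑ether. Its rings B and C carry the same 1,2,4‑trioxygenated thymol pattern.
2. Rings B and C ⇒ formed together in a single heating by a twofold 4π‑opening/6π‑closure (Moore ring expansion) of an O‑linked bis(4‑alkenylcyclobutenone).
3. Bis(cyclobutenone) ⇒ one‑pot iteration: aryl methylsemisquarate + 3‑methylbut‑1‑en‑2‑yllithium, capture of the carbinolate with 3‑chloro‑4‑methylcyclobutenedione, then a second alkenyllithium addition.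
4. Building blocks ⇒ ring A phenol from thymol (para‑methoxylation), the C4 unit from dimethyl squarate + MeLi, and the C5 alkenyl unit from 3‑methylbut‑1‑yne + HBr.
5. Ring order: ring A is bought as thymol, and rings B and C form simultaneously in the last step. No aryl C–O cross‑coupling is used.

Assumption: the SMILES contains no stereocentre and no stereodefined double bond, and the aryl ether axes rotate freely. The target is therefore achiral and needs no stereocontrol. The sp3 carbinol centres of the four‑membered‑ring intermediates are formed unselectively and are erased on aromatisation.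

## Route

Step 1
Reactants: 1 thymol
Product: 3 thymohydroquinone 4‑methyl ether (4‑methoxy‑2‑isopropyl‑5‑methylphenol), via thymoquinone dimethyl monoketal 2 (not isolated)
Conditions: PhI(OAc)2 (2.1 equiv), MeOH, 0 °C to rt; then Zn dust, AcOH, rt (same pot)
Reagents that add atoms: methanol (CO)
Why: Oxidative phenol dearomatisation with PhI(OAc)2 delivers methanol twice to the free para position to give the p‑quinone monoketal, and zinc reduction rearomatises it with loss of one methanol, so the free OH stays next to the isopropyl group and the OMe ends up next to the methyl group without any regiochemical ambiguity.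

Step 2
Reactants: 4 dimethyl squarate
Product: 7 methylsemisquaric acid (3‑hydroxy‑4‑methylcyclobut‑3‑ene‑1,2‑dione), via lithium carbinolate 5 (not isolated), via methyl methylsemisquarate 6 (not isolated)
Conditions: MeLi (1.05 equiv), THF, −78 °C; then 6 M aq HCl, rt to 50 °C; continuous EtOAc extraction
Reagents that add atoms: methyllithium ([Li]C); water (O)
Why: MeLi adds 1,2 to one of the two equivalent squarate carbonyls, acid ionises the carbinol to a methoxy‑stabilised cyclobutenyl cation that collapses to the vinylogous ester 6 (Liebeskind–Moore squarate substitution), and further aqueous acid hydrolyses that ester to the vinylogous acid 7.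

Step 3
Reactants: 7 methylsemisquaric acid
Product: 8 3‑chloro‑4‑methylcyclobut‑3‑ene‑1,2‑dione
Conditions: (COCl)2 (1.5 equiv), DMF (cat.), CH2Cl2, rt to 40 °C; bulb‑to‑bulb distillation (enough made for steps 5 and 6)
Reagents that add atoms: oxalyl chloride (O=C(Cl)C(=O)Cl)
Why: Vilsmeier‑type activation turns the vinylogous carboxylic acid into the vinylogous acid chloride, in the same way that squaric acid gives squaryl dichloride.

Step 4
Reactants: 9 3‑methylbut‑1‑yne
Product: 10 2‑bromo‑3‑methylbut‑1‑ene
Conditions: HBr (1.1 equiv, 33 % in AcOH), Et4NBr (1 equiv), CH2Cl2, 0 to 40 °C; distil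
Reagents that add atoms: hydrogen bromide (Br)
Why: Markovnikov hydrobromination by the hydrogen dibromide ion follows a termolecular AdE3 path without a free vinyl cation, so no hydride shift from the isopropyl CH occurs, and it stops at the deactivated 2‑bromoalkene.

Step 5
Reactants: 3 thymohydroquinone 4‑methyl ether; 8 3‑chloro‑4‑methylcyclobut‑3‑ene‑1,2‑dione
Product: 12 aryl methylsemisquarate (3‑(4‑methoxy‑2‑isopropyl‑5‑methylphenoxy)‑4‑methylcyclobut‑3‑ene‑1,2‑dione), via sodium phenoxide 11 (not isolated)
Conditions: NaH (1.05 equiv), THF, 0 °C; then 8 (1.05 equiv), −78 to 0 °C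
Reagents that add atoms: none
Why: Vinylogous acyl substitution (addition–elimination at the chlorine‑bearing carbon) by the preformed phenoxide makes the ring A–O bond at low temperature, before the acidic ring methyl group can interfere.

Step 6
Reactants: 12 aryl methylsemisquarate; 10 2‑bromo‑3‑methylbut‑1‑ene (used twice as its lithium derivative); 8 3‑chloro‑4‑methylcyclobut‑3‑ene‑1,2‑dione
Product: 17 O‑linked bis(4‑alkenylcyclobutenone) carbinol (diastereomer mixture), via alkenyllithium 13 (not isolated), via first lithium carbinolate 14 (not isolated), via cyclobutenonyl methylsemisquarate 15 (not isolated), via second lithium carbinolate 16 (not isolated)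
Conditions: 10 (2.2 equiv), t‑BuLi (4.3 equiv), Et2O, −78 °C (titrated stock of 13); 12, THF, −78 °C, 13 (1.02 equiv), 30 min; 8 (1.0 equiv), −78 to −45 °C, 1 h; recool to −78 °C, 13 (1.05 equiv), 30 min; sat. aq NH4Cl, −78 °C to rt; fast column on Et3N‑deactivated silica
Reagents that add atoms: none
Why: Proposed new method: the closest known reactions are the regioselective 1,2‑addition of alkenyllithiums to 3‑alkoxy‑4‑alkylcyclobutenediones (Moore–Liebeskind squarate chemistry) and the in‑pot O‑capture of the resulting tertiary carbinolates by acyl or silyl chlorides; here 13 attacks the carbonyl next to the oxygen‑bearing carbon of 12 because the other carbonyl is deactivated as a vinylogous ester, carbinolate 14 displaces chloride from the flat and unhindered vinylogous acid chloride 8 by addition–elimination, and the new 1,2‑dione carbonyl of 15 is far more electrophilic than the neopentyl‑type vinylogous‑ester carbonyl of the first four‑membered ring, so the second portion of 13 adds there with the same regiochemistry, while the labile tertiary allylic ester 15 is never isolated and the two uncontrolled carbinol stereocentres are erased in step 7.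

Step 7
Reactants: 17 O‑linked bis(4‑alkenylcyclobutenone) carbinol
Product: 20 CNP0335608.0 (target), via triphenol 18 (not isolated), via quinone phenol 19 (not isolated)
Conditions: PhMe (0.01 M, degassed, Ar), 110 °C, 3 h; concentrate to 0.1 M; Ag2O (4 equiv), 4 Å MS, rt, 30 min; then MeI (10 equiv), 40 °C, 16 h, dark
Reagents that add atoms: iodomethane (CI)
Why: Proposed new method: this is a twofold Moore ring expansion, known for single 4‑alkenyl‑4‑oxycyclobutenones such as the isopropenyl adduct of dimethyl squarate, in which each four‑membered ring opens by thermal conrotatory 4π electrocyclisation with its oxygen substituent rotating outward and the alkenyl group inward, the dienylketene closes by 6π electrocyclisation and tautomerises so that rings B and C both form in the same heating with the pattern fixed by the addition regiochemistry of step 6, after which Ag2O rapidly oxidises only the ring C hydroquinone to the quinone and Ag2O/MeI (Purdie methylation, as used for juglone) methylates the single remaining phenol under non‑basic conditions; no stereocentre remains.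

## Compound list
1 | thymol (2‑isopropyl‑5‑methylphenol) | CC(C)c1ccc(C)cc1O | starting material
2 | 4,4‑dimethoxy‑2‑isopropyl‑5‑methylcyclohexa‑2,5‑dien‑1‑one | COC1(OC)C=C(C(C)C)C(=O)C=C1C | intermediate
3 | 4‑methoxy‑2‑isopropyl‑5‑methylphenol | COc1cc(C(C)C)c(O)cc1C | intermediate
4 | dimethyl squarate (3,4‑dimethoxycyclobut‑3‑ene‑1,2‑dione) | COC1=C(OC)C(=O)C1=O | starting material
5 | lithium 2,3‑dimethoxy‑1‑methyl‑4‑oxocyclobut‑2‑en‑1‑olate (racemic) | [Li+].[O-]C1(C)C(OC)=C(OC)C1=O | intermediate
6 | 3‑methoxy‑4‑methylcyclobut‑3‑ene‑1,2‑dione | COC1=C(C)C(=O)C1=O | intermediate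
7 | 3‑hydroxy‑4‑methylcyclobut‑3‑ene‑1,2‑dione | CC1=C(O)C(=O)C1=O | intermediate
8 | 3‑chloro‑4‑methylcyclobut‑3‑ene‑1,2‑dione | CC1=C(Cl)C(=O)C1=O | intermediate
9 | 3‑methylbut‑1‑yne | C#CC(C)C | starting material
10 | 2‑bromo‑3‑methylbut‑1‑ene | C=C(Br)C(C)C | intermediate
11 | sodium 4‑methoxy‑2‑isopropyl‑5‑methylphenoxide | [Na+].[O-]c1cc(C)c(OC)cc1C(C)C | intermediate
12 | 3‑(4‑methoxy‑2‑isopropyl‑5‑methylphenoxy)‑4‑methylcyclobut‑3‑ene‑1,2‑dione | COc1cc(C(C)C)c(OC2=C(C)C(=O)C2=O)cc1C | intermediate
13 | 3‑methylbut‑1‑en‑2‑yllithium | [Li]C(=C)C(C)C | intermediate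
14 | lithium 2‑(4‑methoxy‑2‑isopropyl‑5‑methylphenoxy)‑3‑methyl‑1‑(3‑methylbut‑1‑en‑2‑yl)‑4‑oxocyclobut‑2‑en‑1‑olate (racemic) | [Li+].[O-]C1(C(=C)C(C)C)C(=O)C(C)=C1Oc1cc(C)c(OC)cc1C(C)C | intermediate
15 | 3‑{[2‑(4‑methoxy‑2‑isopropyl‑5‑methylphenoxy)‑3‑methyl‑1‑(3‑methylbut‑1‑en‑2‑yl)‑4‑oxocyclobut‑2‑en‑1‑yl]oxy}‑4‑methylcyclobut‑3‑ene‑1,2‑dione (racemic) | CC1=C(Oc2cc(C)c(OC)cc2C(C)C)C(OC2=C(C)C(=O)C2=O)(C(=C)C(C)C)C1=O | intermediate
16 | lithium carbinolate of 17 (diastereomer mixture) | [Li+].[O-]C1(C(=C)C(C)C)C(=O)C(C)=C1OC1(C(=C)C(C)C)C(=O)C(C)=C1Oc1cc(C)c(OC)cc1C(C)C | intermediate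
17 | 4‑hydroxy‑2‑methyl‑4‑(3‑methylbut‑1‑en‑2‑yl)‑3‑{[2‑(4‑methoxy‑2‑isopropyl‑5‑methylphenoxy)‑3‑methyl‑1‑(3‑methylbut‑1‑en‑2‑yl)‑4‑oxocyclobut‑2‑en‑1‑yl]oxy}cyclobut‑2‑en‑1‑one (two racemic diastereomers) | OC1(C(=C)C(C)C)C(=O)C(C)=C1OC1(C(=C)C(C)C)C(=O)C(C)=C1Oc1cc(C)c(OC)cc1C(C)C | intermediate
18 | 3‑[4‑hydroxy‑6‑isopropyl‑2‑(4‑methoxy‑2‑isopropyl‑5‑methylphenoxy)‑3‑methylphenoxy]‑5‑isopropyl‑2‑methylbenzene‑1,4‑diol | COc1cc(C(C)C)c(Oc2c(C)c(O)cc(C(C)C)c2Oc2c(C)c(O)cc(C(C)C)c2O)cc1C | intermediate
19 | 2‑[4‑hydroxy‑6‑isopropyl‑2‑(4‑methoxy‑2‑isopropyl‑5‑methylphenoxy)‑3‑methylphenoxy]‑6‑isopropyl‑3‑methylcyclohexa‑2,5‑diene‑1,4‑dione | COc1cc(C(C)C)c(Oc2c(C)c(O)cc(C(C)C)c2OC2=C(C)C(=O)C=C(C(C)C)C2=O)cc1C | intermediate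
20 | CNP0335608.0, 2‑[6‑isopropyl‑4‑methoxy‑2‑(4‑methoxy‑2‑isopropyl‑5‑methylphenoxy)‑3‑methylphenoxy]‑6‑isopropyl‑3‑methylcyclohexa‑2,5‑diene‑1,4‑dione (achiral) | COc1cc(C(C)C)c(Oc2c(C)c(OC)cc(C(C)C)c2OC2=C(C)C(=O)C=C(C(C)C)C2=O)cc1C | target

## Count and risks
Total steps: 7. Longest linear sequence: 5 (steps 2, 3, 5, 6, 7, from dimethyl squarate).

**Step 7 (most likely to fail).**
- Risks in the heating:
  - The ring B precursor is a tertiary allylic ether of a vinylogous acid. It could undergo a Claisen‑type [3,3] shift or ionise before it opens.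
  - A ketene could be captured by the free carbinol or by phenols already formed.
- Risks in the end game:
  - Ag2O could attack the electron‑rich ring B phenol.
  - MeI could reach the hydroquinone before it is oxidised.
- Fallback, setting out from 16 and coming back at 20: carbinolate 16 is not protonated but capped in the pot with Et3SiCl, giving the O‑triethylsilyl bis(cyclobutenone) F1, which has no free OH. The same twofold thermal ring expansion gives the ring C monosilylated bisphenol F2. Because no quinone is present, both free phenols can be methylated robustly with MeI/K2CO3 in acetone to give the bis(methyl ether) F3. Bu4NF then frees the hindered ring C para‑methoxyphenol F4. PhI(OAc)2 in aqueous MeCN oxidises only this free phenol to the quinone with loss of methanol (oxidative demethylation), which gives 20.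

**Step 6.**
- Risks:
  - Carbinolate 14 may deprotonate the acidic methyl group of 8 instead of displacing chloride.
  - Ester 15 may lose the strongly acidic semisquarate.
  - The bulk of the oxygen substituents may erode the regio‑ or chemoselectivity of the second addition.
- Fallback, setting out from 14 and coming back at 17: this is a convergent union of two preformed cyclobutenones, which avoids 8, 15 and the second alkenyllithium addition. One batch of 14 is capped with Me3SiCl to give the O‑trimethylsilyl cyclobutenone F5. A second batch of 14 is added to F5 (3 equiv, excess recovered, which suppresses further chain growth) in THF/DMPU at −40 to 0 °C. Addition–elimination at the aryloxy‑bearing carbon of F5 expels the phenoxide of 3, which is recycled, and gives the O‑trimethylsilyl bis(cyclobutenone) F6. HF·pyridine at 0 °C then releases 17.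

**Step 1.**
- Risks:
  - Ortho attack may give a dimerising o‑quinone ketal.
  - Hydrolysis of ketal 2 to thymoquinone would lead, after Zn reduction, to thymohydroquinone.
- Fallback, setting out from 1 and coming back at 3: this uses halogenation and copper‑catalysed C–O coupling instead of dearomatisation. NBS in MeCN at 0 °C brominates para to the OH to give 4‑bromothymol F7. NaOMe with CuBr (cat.) in DMF/MeOH at 110 °C then replaces bromide by methoxide to give 3.

## Further compounds
F1 | step 7 | O‑triethylsilyl ether of 17 (diastereomer mixture) | CC[Si](CC)(CC)OC1(C(=C)C(C)C)C(=O)C(C)=C1OC1(C(=C)C(C)C)C(=O)C(C)=C1Oc1cc(C)c(OC)cc1C(C)C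
F2 | step 7 | 3‑[4‑hydroxy‑6‑isopropyl‑2‑(4‑methoxy‑2‑isopropyl‑5‑methylphenoxy)‑3‑methylphenoxy]‑5‑isopropyl‑2‑methyl‑4‑(triethylsilyloxy)phenol | COc1cc(C(C)C)c(Oc2c(C)c(O)cc(C(C)C)c2Oc2c(C)c(O)cc(C(C)C)c2O[Si](CC)(CC)CC)cc1C
F3 | step 7 | bis(methyl ether) of F2 | COc1cc(C(C)C)c(Oc2c(C)c(OC)cc(C(C)C)c2Oc2c(C)c(OC)cc(C(C)C)c2O[Si](CC)(CC)CC)cc1C
F4 | step 7 | 6‑isopropyl‑4‑methoxy‑3‑methyl‑2‑[6‑isopropyl‑4‑methoxy‑2‑(4‑methoxy‑2‑isopropyl‑5‑methylphenoxy)‑3‑methylphenoxy]phenol | COc1cc(C(C)C)c(Oc2c(C)c(OC)cc(C(C)C)c2Oc2c(C)c(OC)cc(C(C)C)c2O)cc1C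
F5 | step 6 | 3‑(4‑methoxy‑2‑isopropyl‑5‑methylphenoxy)‑2‑methyl‑4‑(3‑methylbut‑1‑en‑2‑yl)‑4‑(trimethylsilyloxy)cyclobut‑2‑en‑1‑one (racemic) | C[Si](C)(C)OC1(C(=C)C(C)C)C(=O)C(C)=C1Oc1cc(C)c(OC)cc1C(C)C
F6 | step 6 | O‑trimethylsilyl ether of 17 (diastereomer mixture) | C[Si](C)(C)OC1(C(=C)C(C)C)C(=O)C(C)=C1OC1(C(=C)C(C)C)C(=O)C(C)=C1Oc1cc(C)c(OC)cc1C(C)C
F7 | step 1 | 4‑bromothymol (4‑bromo‑2‑isopropyl‑5‑methylphenol) | CC(C)c1cc(Br)c(C)cc1O
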